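**Plan**

- Retrosynthesis: remove the nine benzyl ethers; take the C3–O bond of the upper unit back to a C3–B(MIDA) bond; cut the two ring C bonds C2–C3 and C4–C4a of the upper unit together, leaving an O-aryl oxocarbenium ion (ring A, O1, C2, ring B) and an (E)-alkene C3=C4 standing on C8 of the lower unit; cut the C4–C8 bond (Suzuki–Miyaura) and the C8–Br bond back to (−)-epigallocatechin.
- Enabling feature: C2 of the upper unit carries both the aryl ether oxygen O1 of ring A and the para-oxygenated ring B, so it can be an oxocarbenium carbon. C4 is benzylic to the 2,4,6-trioxygenated ring A of the lower unit (through C8), so a cation there is strongly stabilised. Ring A of the upper unit is a symmetrical 1,3,5-trioxygenated benzene with two equivalent nucleophilic ortho carbons.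
- Forward: the lower unit is bought as (−)-epigallocatechin, benzylated, brominated at C8 and vinylated; ring C of the upper unit is then closed in one operation, its rings A and B arriving ready-made in a mixed acetal; C–B is oxidised to C–OH; global hydrogenolysis ends the route.
- Stereochemistry: C2 and C3 of the lower unit come from (−)-epigallocatechin. C2, C3 and C4 of the upper unit are set in the key step (relative configuration from the trans-diaxial ring closure, absolute sense from a chiral counter-anion), and C3 passes through the C–B oxidation with retention.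

Key step: step 7

Assumption: the sense of facial induction of the chiral acid in step 7 cannot be derived with certainty beforehand; the route is written for the enantiomer of the acid that gives 14, identified by a trial that shows which face of the oxocarbenium ion is shielded.

**Route**

Step 1
Reactants: 1 4-(benzyloxy)benzaldehyde
Product: 2 4-(benzyloxy)benzaldehyde dimethyl acetal
Conditions: HC(OMe)3, p-TsOH·H2O (cat.), MeOH, rt; NaHCO3 quench
Reagents that add atoms: trimethyl orthoformate COC(OC)OC; methanol CO
Why: Acid-catalysed acetalisation of an aromatic aldehyde, driven by the orthoformate as water scavenger; no stereocentre is formed.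

Step 2
Reactants: 2 4-(benzyloxy)benzaldehyde dimethyl acetal; 3 3,5-bis(benzyloxy)phenol
Product: 5 racemic O-aryl O-methyl acetal 1,3-bis(benzyloxy)-5-{[4-(benzyloxy)phenyl](methoxy)methoxy}benzene, via α-chloro ether 4 (not isolated)
Conditions: AcCl, Zn(OAc)2 (cat.), CH2Cl2, 0 °C → rt, evaporation; then 3, NaH, THF/DMF, −20 → 0 °C; Et3N-buffered work-up
Reagents that add atoms: none
Why: Acetyl chloride exchanges one methoxy group of the acetal for chloride (the way chloromethyl methyl ether is made from dimethoxymethane), and the sodium phenoxide of 3 then undergoes Williamson-type O-alkylation as in the MOM protection of phenols; the acetal carbon is racemic and becomes planar in step 7.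

Step 3
Reactants: 6 (−)-epigallocatechin (2R,3R)
Product: 7 5,7,3',4',5'-penta-O-benzyl-(−)-epigallocatechin (2R,3R)
Conditions: BnBr, K2CO3, DMF, 0 °C → rt, argon
Reagents that add atoms: benzyl bromide BrCc1ccccc1
Why: Williamson etherification of the five phenols only, since the carbonate does not deprotonate the secondary alcohol; the mild base and exclusion of oxygen should leave C2 and C3 untouched.

Step 4
Reactants: 7 5,7,3',4',5'-penta-O-benzyl-(−)-epigallocatechin
Product: 8 3,5,7,3',4',5'-hexa-O-benzyl-(−)-epigallocatechin (2R,3R)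
Conditions: NaH, BnBr, n-Bu4NI (cat.), DMF, 0 °C → rt
Reagents that add atoms: benzyl bromide BrCc1ccccc1
Why: Williamson etherification of the remaining secondary alcohol through its sodium alkoxide, which removes the only group that could trap the oxocarbenium ion of step 7; no stereocentre is touched.

Step 5
Reactants: 8 3,5,7,3',4',5'-hexa-O-benzyl-(−)-epigallocatechin
Product: 9 8-bromo-3,5,7,3',4',5'-hexa-O-benzyl-(−)-epigallocatechin (2R,3R)
Conditions: NBS, CH2Cl2, −78 °C → rt
Reagents that add atoms: N-bromosuccinimide BrN1C(=O)CCC1=O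
Why: Electrophilic aromatic bromination of the phloroglucinol-type ring A, which should go to C8 as is usual for benzylated flavan-3-ols (ring A is far more electron-rich than the pyrogallol triether ring B, and C8 is preferred over C6).

Step 6
Reactants: 9 8-bromo-3,5,7,3',4',5'-hexa-O-benzyl-(−)-epigallocatechin; 10 (E)-2-(4,4,5,5-tetramethyl-1,3,2-dioxaborolan-2-yl)vinylboronic acid MIDA ester
Product: 11 (E)-2-[3,5,7,3',4',5'-hexa-O-benzyl-(−)-epigallocatechin-8-yl]vinylboronic acid MIDA ester
Conditions: Pd(OAc)2 (5 mol %), SPhos (10 mol %), anhydrous K3PO4, THF, 60 °C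
Reagents that add atoms: none
Why: Suzuki–Miyaura coupling in which only the tricoordinate pinacol boronate end transmetalates, while the tetracoordinate B(MIDA) end is inert under anhydrous base; the (E) geometry is retained and the biaryl phosphine copes with the di-ortho-substituted bromide.

Step 7
Reactants: 5 racemic O-aryl O-methyl acetal; 11 (E)-2-[3,5,7,3',4',5'-hexa-O-benzyl-(−)-epigallocatechin-8-yl]vinylboronic acid MIDA ester
Product: 14 nona-O-benzyl 3-boryl cycloadduct (upper unit 5,7,4'-tri-O-benzyl-3-deoxy-3-[B(MIDA)]flavan with 2,3-cis-3,4-trans ring C joined C4→C8 to the hexa-O-benzyl-epigallocatechin unit), via oxocarbenium ion 12 (not isolated), via benzylic cation 13 (not isolated)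
Conditions: 3,3'-bis(2,4,6-triisopropylphenyl)-1,1'-binaphthyl-2,2'-diyl N-triflylphosphoramide (10 mol %, of the handedness that delivers 14), 5 Å MS, CH2Cl2, −60 → −20 °C, slow addition of 5 (1.5 equiv)
Reagents that add atoms: none
Why: Proposed new method: the chiral acid ionises acetal 5 with loss of methanol to the (E)-O-aryl oxocarbenium ion 12 (a cationic 2-oxadiene, C4a=C8a–O1=C2), whose C2 is attacked by the boron-bearing alkene carbon of 11, the site made nucleophilic both by the 2,4,6-trioxygenated ring A of the epigallocatechin unit and by the σ-donating tetracoordinate C–B(MIDA) bond, to give the quinone-methide-like benzylic cation 13, which is captured by an ortho carbon of the phloroglucinol ring. The closest known reaction type is the oxa-Povarov reaction of O-aryl oxocarbenium ions with styrenes (Prins addition followed by Friedel–Crafts closure), and for control by a chiral anion the Povarov reaction catalysed by chiral phosphoric acids. Ring C closes at C4–C4a in a 6-exo-trig Friedel–Crafts alkylation, so that the whole event is a stepwise formal inverse-electron-demand [4+2] annulation. The first C–C bond formation is expected to be reversible, because 13 can fragment back to two stabilised partners, so the ring closure should select the half-chair with the C2 aryl group equatorial and the C3 boryl and C4 aryl groups trans-diaxial: the bulky B(MIDA) cage stays anti to the C4 aryl group, which stands pseudo-axial to avoid peri strain with the 5-benzyloxy group of ring A, and this arrangement is the 2,3-cis-3,4-trans configuration of the target. The absolute sense at C2, and with it at C3 and C4, is set by the chiral counter-anion that pairs with 12 and shields one of its enantiotopic faces, the distant stereocentres of the lower unit not being expected to help, and the isomer from the other face is a diastereomer that is removed by chromatography. The step needs regioselective attack by the alkene, secured by the joint push of the aryl ring and the C–B bond, chemoselectivity against vinyl transfer from boron and protodeboronation, secured by the coordinatively saturated boron of the MIDA boronate, and a single site of ring closure, secured by the symmetry of the 3,5-bis(benzyloxy)phenoxy ring.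

Step 8
Reactants: 14 nona-O-benzyl 3-boryl cycloadduct
Product: 15 nona-O-benzyl-epiafzelechin-(4β→8)-epigallocatechin with free 3-OH in the upper unit (2R,3R,4R; lower unit 2R,3R)
Conditions: NaOH (aq), THF, rt; then 30 % H2O2, 0 °C
Reagents that add atoms: hydrogen peroxide OO
Why: Aqueous base hydrolyses the MIDA ligand and hydroperoxide adds to boron, after which C3 migrates from boron to oxygen with retention (boronate oxidation, as in the hydroboration–oxidation of flav-3-enes to flavan-3-ols), so the axial C–B bond becomes the axial 3-OH cis to the C2 aryl group.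

Step 9
Reactants: 15 nona-O-benzyl-epiafzelechin-(4β→8)-epigallocatechin
Product: 16 epiafzelechin-(4β→8)-epigallocatechin, CNP0290824.1 (upper unit 2R,3R,4R; lower unit 2R,3R)
Conditions: H2 (1 atm), Pd(OH)2/C, THF/MeOH/H2O, rt; filtration, lyophilisation
Reagents that add atoms: none
Why: Hydrogenolysis of the eight aryl benzyl ethers and the one alkyl benzyl ether under neutral conditions, as is standard for benzylated proanthocyanidins, leaves the acid-labile C4–C8 bond and all five stereocentres untouched.

**Compound list**

1 | 4-(benzyloxy)benzaldehyde | O=Cc1ccc(OCc2ccccc2)cc1 | starting material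
2 | 4-(benzyloxy)benzaldehyde dimethyl acetal | COC(OC)c1ccc(OCc2ccccc2)cc1 | intermediate
3 | 3,5-bis(benzyloxy)phenol | Oc1cc(OCc2ccccc2)cc(OCc2ccccc2)c1 | starting material
4 | α-chloro ether 1-(benzyloxy)-4-[chloro(methoxy)methyl]benzene (racemic, not isolated) | COC(Cl)c1ccc(OCc2ccccc2)cc1 | intermediate
5 | O-aryl O-methyl acetal 1,3-bis(benzyloxy)-5-{[4-(benzyloxy)phenyl](methoxy)methoxy}benzene (racemic) | COC(Oc1cc(OCc2ccccc2)cc(OCc2ccccc2)c1)c1ccc(OCc2ccccc2)cc1 | intermediate
6 | (−)-epigallocatechin (2R,3R) | Oc1cc(O)c2c(c1)O[C@H](c1cc(O)c(O)c(O)c1)[C@H](O)C2 | starting material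
7 | 5,7,3',4',5'-penta-O-benzyl-(−)-epigallocatechin (2R,3R) | c1ccc(cc1)COc1cc(OCc2ccccc2)c2c(c1)O[C@H](c1cc(OCc3ccccc3)c(OCc3ccccc3)c(OCc3ccccc3)c1)[C@H](O)C2 | intermediate
8 | 3,5,7,3',4',5'-hexa-O-benzyl-(−)-epigallocatechin (2R,3R) | c1ccc(cc1)COc1cc(OCc2ccccc2)c2c(c1)O[C@H](c1cc(OCc3ccccc3)c(OCc3ccccc3)c(OCc3ccccc3)c1)[C@H](OCc1ccccc1)C2 | intermediate
9 | 8-bromo-3,5,7,3',4',5'-hexa-O-benzyl-(−)-epigallocatechin (2R,3R) | c1ccc(cc1)COc1cc(OCc2ccccc2)c2c(c1Br)O[C@H](c1cc(OCc3ccccc3)c(OCc3ccccc3)c(OCc3ccccc3)c1)[C@H](OCc1ccccc1)C2 | intermediate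
10 | (E)-2-(4,4,5,5-tetramethyl-1,3,2-dioxaborolan-2-yl)vinylboronic acid MIDA ester | CC1(C)OB(OC1(C)C)/C=C/[B-]12OC(=O)C[N+]1(C)CC(=O)O2 | starting material
11 | (E)-2-[3,5,7,3',4',5'-hexa-O-benzyl-(−)-epigallocatechin-8-yl]vinylboronic acid MIDA ester (2R,3R) | c1ccc(cc1)COc1cc(OCc2ccccc2)c2c(c1/C=C/[B-]34OC(=O)C[N+]3(C)CC(=O)O4)O[C@H](c1cc(OCc3ccccc3)c(OCc3ccccc3)c(OCc3ccccc3)c1)[C@H](OCc1ccccc1)C2 | intermediate
12 | (E)-O-[3,5-bis(benzyloxy)phenyl] oxocarbenium ion of 4-(benzyloxy)benzaldehyde, as ion pair with the catalyst anion (not isolated) | c1ccc(cc1)COc1ccc(/C=[O+]/c2cc(OCc3ccccc3)cc(OCc3ccccc3)c2)cc1 | intermediate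
13 | benzylic cation after C2–C3 bond formation, C2 and C3 configured as in 14, as ion pair with the catalyst anion (not isolated) | c1ccc(cc1)COc1ccc([C@@H](Oc2cc(OCc3ccccc3)cc(OCc3ccccc3)c2)[C@@H]([CH+]c2c(OCc3ccccc3)cc(OCc3ccccc3)c3c2O[C@H](c2cc(OCc4ccccc4)c(OCc4ccccc4)c(OCc4ccccc4)c2)[C@H](OCc2ccccc2)C3)[B-]23OC(=O)C[N+]2(C)CC(=O)O3)cc1 | intermediate
14 | nona-O-benzyl 3-boryl cycloadduct: 2,3-cis-3,4-trans upper ring C with B(MIDA) at C3, same spatial arrangement as the target (CIP 2S,3R,4R, the C2 letter changing only because boron ranks below carbon), joined C4→C8 to the (2R,3R) lower unit | c1ccc(cc1)COc1ccc([C@H]2Oc3cc(OCc4ccccc4)cc(OCc4ccccc4)c3[C@H](c3c(OCc4ccccc4)cc(OCc4ccccc4)c4c3O[C@H](c3cc(OCc5ccccc5)c(OCc5ccccc5)c(OCc5ccccc5)c3)[C@H](OCc3ccccc3)C4)[C@H]2[B-]34OC(=O)C[N+]3(C)CC(=O)O4)cc1 | intermediate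
15 | nona-O-benzyl-epiafzelechin-(4β→8)-epigallocatechin, free 3-OH in the upper unit (2R,3R,4R; lower unit 2R,3R) | c1ccc(cc1)COc1ccc([C@H]2Oc3cc(OCc4ccccc4)cc(OCc4ccccc4)c3[C@H](c3c(OCc4ccccc4)cc(OCc4ccccc4)c4c3O[C@H](c3cc(OCc5ccccc5)c(OCc5ccccc5)c(OCc5ccccc5)c3)[C@H](OCc3ccccc3)C4)[C@H]2O)cc1 | intermediate
16 | epiafzelechin-(4β→8)-epigallocatechin, CNP0290824.1 (upper unit 2R,3R,4R; lower unit 2R,3R) | Oc1ccc([C@H]2Oc3cc(O)cc(O)c3[C@H](c3c(O)cc(O)c4c3O[C@H](c3cc(O)c(O)c(O)c3)[C@H](O)C4)[C@H]2O)cc1 | target

**Step count and risks**

Total step count: 9. Longest linear sequence: 7 steps (steps 3 to 9, from (−)-epigallocatechin 6).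

Steps most likely to fail:

Step 7. The catalyst may give poor facial selectivity with respect to the distant stereocentres of the lower unit. The ring closure may run through the all-equatorial half-chair and give the 2,3-trans-3,4-trans ring. The oxocarbenium ion may be consumed by Friedel–Crafts self-condensation with the electron-rich rings, or the acetal may ionise by loss of the aryloxy group instead of methanol. The fallback uses the known Lewis-acid-mediated C4–C8 coupling of benzylated flavan-3-ols; it sets out from 8 and comes back to the route at 15. Purchased (−)-epiafzelechin F1 is benzylated at its three phenols (BnBr, K2CO3, DMF) to 5,7,4'-tri-O-benzyl-epiafzelechin F2. Oxidation at the benzylic C4 with DDQ in CH2Cl2 in the presence of 2-ethoxyethanol should give 4β-(2-ethoxyethoxy)-5,7,4'-tri-O-benzyl-epiafzelechin F3. Ionisation of F3 with TMSOTf (cat.) in CH2Cl2 at −78 °C in the presence of an excess of 8 (3 to 4 equiv) should lead to attack of C8 of 8 on the C4 cation anti to the axial 3-OH, which gives 15 directly.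

Step 6. Oxidative addition of zerovalent palladium into the di-ortho-alkoxy, electron-rich bromide may be slow, so that protodeboronation of the pinacol boronate or erosion of the MIDA group takes over. The fallback reverses the polarity of the two partners; it sets out from 9 and comes back at 11. Bromine–lithium exchange (n-BuLi, THF, −78 °C), trapping with B(OiPr)3 and aqueous NH4Cl work-up should give 3,5,7,3',4',5'-hexa-O-benzyl-(−)-epigallocatechin-8-boronic acid F4. This is coupled with commercial (E)-(2-bromovinyl)boronic acid MIDA ester (Br/C=C/[B-]12OC(=O)C[N+]1(C)CC(=O)O2) under Pd(OAc)2, SPhos and anhydrous K3PO4 in THF at 45 °C, so that oxidative addition takes place at the unhindered vinyl bromide.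

Step 2. The ambident phenoxide may be alkylated at carbon by the readily ionising chloro ether, and the acetal 5 may be lost by hydrolysis during isolation. The fallback avoids both the chloro ether and the phenoxide; it sets out from 2 and comes back at 5. Treatment of 2 with TESOTf and 2,4,6-collidine in CH2Cl2 at 0 °C should give 1-{[4-(benzyloxy)phenyl](methoxy)methyl}-2,4,6-trimethylpyridinium triflate F5. Addition of the neutral phenol 3 to this salt in the same flask should displace collidine at the acetal carbon and give 5 under buffered, non-acidic conditions.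

**Further compounds**

F1 | step 7 | (−)-epiafzelechin (2R,3R), purchased | Oc1ccc(cc1)[C@H]1Oc2cc(O)cc(O)c2C[C@H]1O
F2 | step 7 | 5,7,4'-tri-O-benzyl-epiafzelechin (2R,3R) | c1ccc(cc1)COc1ccc(cc1)[C@H]1Oc2cc(OCc3ccccc3)cc(OCc3ccccc3)c2C[C@H]1O
F3 | step 7 | 4β-(2-ethoxyethoxy)-5,7,4'-tri-O-benzyl-epiafzelechin | c1ccc(cc1)COc1ccc(cc1)[C@H]1Oc2cc(OCc3ccccc3)cc(OCc3ccccc3)c2[C@H](OCCOCC)[C@H]1O
F4 | step 6 | 3,5,7,3',4',5'-hexa-O-benzyl-(−)-epigallocatechin-8-boronic acid (2R,3R) | c1ccc(cc1)COc1cc(OCc2ccccc2)c2c(c1B(O)O)O[C@H](c1cc(OCc3ccccc3)c(OCc3ccccc3)c(OCc3ccccc3)c1)[C@H](OCc1ccccc1)C2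
F5 | step 2 | 1-{[4-(benzyloxy)phenyl](methoxy)methyl}-2,4,6-trimethylpyridinium triflate (racemic) | COC(c1ccc(OCc2ccccc2)cc1)[n+]1c(C)cc(C)cc1C.[O-]S(=O)(=O)C(F)(F)F
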